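Target is slow to appear in Monday's large charge, so the first question is whether its pace follows the substrate at all.

in all of them: gas phase 0.63 mM (held)

| charge | substrate | remark | time |
|---|---|---|---|
| Sunday's | 2.4 mM | run made earlier |  |
| Monday's | 17 mM | run made earlier |  |
| west | 25 mM |  | 80 min |
| north | 8.0 mM |  | 80 min |
| north-east | 15 mM |  | 80 min |
| north-west | 4.0 mM |  | 80 min |

| run | time / min | target / % | substrate / % |
|---|---|---|---|
| Sunday's | 5.00 | 5.0 | 89.9 |
| Sunday's | 6.00 | 5.7 | 87.6 |
| Sunday's | 10.0 | 10.6 | 78.5 |
| Sunday's | 15.0 | 15.8 | 67.9 |
| Sunday's | 25.0 | 22.7 | 53.5 |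
| Sunday's | 40.0 | 27.0 | 40.4 |
| Sunday's | 60.0 | 28.1 | 32.0 |
| Monday's | 3.00 | 1.1 | 94.6 |
| Monday's | 8.00 | 2.2 | 87.7 |
| Monday's | 15.0 | 4.9 | 79.1 |
| Monday's | 25.0 | 8.3 | 66.7 |
| Monday's | 30.0 | 8.7 | 61.9 |
| Monday's | 40.0 | 11.4 | 52.5 |
| Monday's | 60.0 | 15.5 | 37.4 |

(standard deviation of a reading: 0.5 percentage points)

- at the start none of the gas phase is in solution

* the flasks put in order of amount of target, in percent of the substrate charged, best first, at 80 min (west / north / north-east / north-west)
* the amount of target, in percent of the substrate charged of the flask you put first, at 80 min
* the amount of target, in percent of the substrate charged of the flask you put last, at 80 min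

At 25.0 min, Monday's flask holds 1.41 mM of target and Sunday's 0.545 mM, a ratio of 2.59, although Monday's charge is 7.08 times Sunday's. Monday's pace therefore lags its charge, and the concentration to watch is dissolved gas, which starts at none and is fed towards a saturation of 0.63 mM, less than either charge. Gas uptake looks like the rate-limiting step in Monday's larger charge.

What does that uptake pay for? Monday's flask averages 2.64 mM h⁻¹ of target over its 60.0 min. Call this the gas allowance: multiplied by the time and divided by the charge, it estimates the fraction of the charge turned into target at Monday's pace. By 80 min that is 14.1% for west, 23.4% for north-east, 43.9% for north and 87.8% for north-west.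

Which flasks does the allowance actually bind? Sunday's small charge flattens near 28.1%, a reading at 60.0 min, and the allowances of north and north-west stand above it. My own estimate is thus west last at about 14.1%, and north-west first at about 28.1%, since its allowance is wider than those of the other flasks.

The forecast gives north-west > north > north-east > west, with 29.5% first and 15.5% last, a little above mine at both ends, and says of the first flask that “it still leads”.

The flasks come out north-west > north > north-east > west, with 24.9% in north-west and 14.2% in west.

    gas phase ⇌ dissolved gas, rate k1*(csat - [dissolved gas]) (kL = 0.107 min⁻¹)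
    substrate + dissolved gas ⇌ target (K = 2030 M⁻¹, k = 128 M⁻¹ min⁻¹)
    substrate → side product (k = 0.0123 min⁻¹)
    dissolved gas ⇌ dormant form (K = 9.25, k = 0.0761 min⁻¹)

West's allowance of 14.1% stands beside that 14.2%, and at 80.0 min west's dissolved gas is 0.261 mM, less than the saturation of 0.63 mM. North-west left until 20 min has an allowance of 22.0% and reads 16.4% of target, with 64% of its charge still substrate.

(The earlier runs and the new flask were computed for substances that don't exist; scatter was added.)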